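**Plan** (carbon labels follow germacrane numbering: C12 lactone carbonyl, C13 exocyclic methylene, C14 methyl, C15 oxygenated methylene)
- Cuts, in retrosynthetic order: the C15–O ester; ring bond C5–C6 (Nozaki–Hiyama–Kishi); the lactone O–C8 bond together with the C1=C10 π bond, both traced to one cyclopropyl carbinol; C1–C2 (alkylzinc + enal); C7–C8 (Rh 1,4-addition).
- Enabling feature: the lactone oxygen on C8 is homoallylic to the C1=C10 E-olefin (O–C8–C9–C10=C1). The γ-lactone ring and this olefin are therefore the retron of a cyclopropylcarbinyl→homoallyl rearrangement of a C8–C9–C10 cyclopropane that carries OH on C1 and the acrylate ester on C7.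
- Forward order: open chain C6–C7–C11(=C13)–C12 with an isobutenyl group (C8, C10, C14, C1) → cyclopropane → γ-lactone and E-olefin in one strain-releasing step → ten-membered carbocycle → side-chain ester.
- Stereochemistry: C7 from (S)-BINAP/Rh; a temporary C1 carbinol from (−)-MIB steers the Simmons–Smith reaction and is then destroyed; C8 by inversion at the cyclopropane; C6 in the macrocyclisation. Olefin geometries come from SeO2 (E-methyl), anti-carbomagnesiation/iodination (C4=C5) and the rearrangement (C1=C10).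

Key step: step 9

Remark: 27 and 28 are racemic, which is immaterial because their stereocentre is lost in step 15.

**Step 1**
Reactants: 1 2-[(tert-butyldimethylsilyl)oxy]acetaldehyde; 2 tert-butyl 2-(triphenyl-λ5-phosphanylidene)acetate
Product: 3 tert-butyl (2E)-4-[(tert-butyldimethylsilyl)oxy]but-2-enoate
Conditions: CH2Cl2, rt
Reagents that add atoms: none
Why: Wittig olefination with a stabilised ylide should give the (E)-enoate selectively; no stereocentre is formed.

**Step 2**
Reactants: 3 tert-butyl (2E)-4-[(tert-butyldimethylsilyl)oxy]but-2-enoate; 4 (2-methylprop-1-en-1-yl)boronic acid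
Product: 5 tert-butyl (3R)-3-{[(tert-butyldimethylsilyl)oxy]methyl}-5-methylhex-4-enoate
Conditions: Rh(acac)(C2H4)2 (3 mol %), (S)-BINAP, 4 (3 equiv), dioxane/H2O 10:1, 100 °C
Reagents that add atoms: none
Why: Hayashi–Miyaura Rh-catalysed asymmetric 1,4-addition: the alkenyl–Rh/(S)-BINAP complex should add to the α-si face of the (E)-enoate and so set C7 (3R in 5) under catalyst control.

**Step 3**
Reactants: 5 tert-butyl (3R)-3-{[(tert-butyldimethylsilyl)oxy]methyl}-5-methylhex-4-enoate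
Product: 8 tert-butyl 2-[(2S)-1-[(tert-butyldimethylsilyl)oxy]-4-methylpent-3-en-2-yl]prop-2-enoate, via Mannich base 6 (not isolated), via trimethylammonium iodide 7 (not isolated)
Conditions: LDA (from i-Pr2NH, n-BuLi), THF, −78 °C; Me2N=CH2+ I−, −78 °C → rt; then MeI, MeOH, rt; then aq NaHCO3, CH2Cl2
Reagents that add atoms: Eschenmoser's salt (N,N-dimethylmethyleneiminium iodide), C=[N+](C)C.[I-]
Why: Ester α-methylenation (Mannich reaction of the lithium enolate with Eschenmoser's salt, N-methylation, E1cB loss of trimethylamine under mild base) should install the acrylate without touching C7; the C2 centre of 6 and 7 is transient.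

**Step 4**
Reactants: 8 tert-butyl 2-[(2S)-1-[(tert-butyldimethylsilyl)oxy]-4-methylpent-3-en-2-yl]prop-2-enoate
Product: 10 tert-butyl 2-[(2S,3E)-1-[(tert-butyldimethylsilyl)oxy]-4-methyl-5-oxopent-3-en-2-yl]prop-2-enoate, via allylic alcohol 9 (not isolated)
Conditions: SeO2 (0.5 equiv), t-BuOOH, CH2Cl2, rt; then MnO2, CH2Cl2, rt
Reagents that add atoms: selenium dioxide, O=[Se]=O; tert-butyl hydroperoxide, CC(C)(C)OO
Why: SeO2 allylic oxidation (ene reaction then [2,3]-shift) should attack only the (E)-methyl group of the electron-rich trisubstituted olefin, and MnO2 should take the allylic alcohol on to the (E)-enal; the acrylate is too electron-poor to react.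

**Step 5**
Reactants: 11 prop-2-yn-1-ol; 12 vinylmagnesium bromide
Product: 14 (2Z)-2-(iodomethylidene)but-3-en-1-ol, via alkenylmagnesium alkoxide 13 (not isolated)
Conditions: 12 (2.5 equiv), CuI (10 mol %), THF, −20 °C → rt; then I2, −40 → 0 °C; aq NH4Cl
Reagents that add atoms: iodine, II
Why: Cu-catalysed anti-carbomagnesiation of the propargylic alkoxide should put the vinyl group on the internal carbon and a chelated Mg on the terminal carbon cis to CH2O, so iodinolysis with retention gives the iodoalkene with I cis to CH2OH (the C4=C5 geometry of the target).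

**Step 6**
Reactants: 14 (2Z)-2-(iodomethylidene)but-3-en-1-ol
Product: 15 tert-butyl{[(2Z)-2-(iodomethylidene)but-3-en-1-yl]oxy}diphenylsilane
Conditions: TBDPSCl, imidazole, CH2Cl2, 0 °C → rt
Reagents that add atoms: tert-butyl(chloro)diphenylsilane, CC(C)(C)[Si](Cl)(c1ccccc1)c1ccccc1
Why: Imidazole-mediated silylation of a primary alcohol should proceed without affecting the iodoalkene or the diene.

**Step 7**
Reactants: 10 tert-butyl 2-[(2S,3E)-1-[(tert-butyldimethylsilyl)oxy]-4-methyl-5-oxopent-3-en-2-yl]prop-2-enoate; 15 tert-butyl{[(2Z)-2-(iodomethylidene)but-3-en-1-yl]oxy}diphenylsilane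
Product: 18 tert-butyl 2-[(2S,3E,5S,8Z)-1-[(tert-butyldimethylsilyl)oxy]-8-{[(tert-butyldiphenylsilyl)oxy]methyl}-5-hydroxy-9-iodo-4-methylnona-3,8-dien-2-yl]prop-2-enoate, via alkyldiethylborane 16 (not isolated), via dialkylzinc 17 (not isolated)
Conditions: 15 (2.5 equiv), Et2BH (from BH3·SMe2, Et3B), Et2O, 0 °C → rt; Et2Zn, 0 °C, then volatiles off in vacuo; then 10, (−)-MIB (5 mol %), toluene, −20 → 0 °C; aq NH4Cl
Reagents that add atoms: none
Why: Hydroboration of the terminal vinyl group and boron–zinc exchange should give a dialkylzinc, whose amino-alcohol-catalysed enantioselective 1,2-addition to the enal should occur on the Si face and set the C1 carbinol (5S) under catalyst control, independent of the remote C7 centre.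

**Step 8**
Reactants: 18 tert-butyl 2-[(2S,3E,5S,8Z)-1-[(tert-butyldimethylsilyl)oxy]-8-{[(tert-butyldiphenylsilyl)oxy]methyl}-5-hydroxy-9-iodo-4-methylnona-3,8-dien-2-yl]prop-2-enoate
Product: 19 tert-butyl 2-{(1S)-2-[(tert-butyldimethylsilyl)oxy]-1-[(1R,2S)-2-{(1S,4Z)-4-{[(tert-butyldiphenylsilyl)oxy]methyl}-1-hydroxy-5-iodopent-4-en-1-yl}-2-methylcyclopropyl]ethyl}prop-2-enoate
Conditions: Et2Zn, CH2I2, CH2Cl2, −10 → 0 °C
Reagents that add atoms: diiodomethane, ICI
Why: Hydroxyl-directed Simmons–Smith cyclopropanation (Furukawa modification): the zinc alkoxide should deliver CH2 to the adjacent trisubstituted olefin syn to the C1–O bond in the allylic-strain-minimised conformer, which sets C8 and C10, while the electron-poor acrylate and iodoalkene stay intact.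

**Step 9**
Reactants: 19 tert-butyl 2-{(1S)-2-[(tert-butyldimethylsilyl)oxy]-1-[(1R,2S)-2-{(1S,4Z)-4-{[(tert-butyldiphenylsilyl)oxy]methyl}-1-hydroxy-5-iodopent-4-en-1-yl}-2-methylcyclopropyl]ethyl}prop-2-enoate
Product: 20 (4S,5S)-4-{[(tert-butyldimethylsilyl)oxy]methyl}-5-[(2E,6Z)-6-{[(tert-butyldiphenylsilyl)oxy]methyl}-7-iodo-2-methylhepta-2,6-dien-1-yl]-3-methylideneoxolan-2-one
Conditions: BF3·OEt2 (0.3 equiv), CH2Cl2, −78 → −30 °C
Reagents that add atoms: none
Why: Proposed new method: BF3 should ionise the C1 carbinol to a bisected cyclopropylcarbinyl cation whose charge is shared with C8, and the carbonyl oxygen of the tert-butyl acrylate on C7 should attack C8 anti to the breaking C8–C10 bond while the C10=C1 π bond forms, the O-tert-butyl lactonium ion then losing isobutene to give the α-methylene-γ-lactone. The closest known reaction types are the Julia–Johnson cyclopropylcarbinyl→homoallyl rearrangement with halide capture, stereoinvertive substitution of cyclopropyl carbinols at the more substituted ring carbon, and cation capture by tert-butyl esters in halolactonisation; what is new is the intramolecular ester termination. The lactone closes by a 5-exo-tet C–O bond formation at C8, the cleaved C8–C10 bond being exocyclic to the new ring. C8 is set by inversion at the cyclopropane carbon (1R in 19 becomes 5S in 20), so its configuration is relayed from the C1 carbinol through the directed cyclopropanation, while C7 is untouched and the C1 and C10 stereocentres are consumed. The step needs attack at C8 and not at C9 or C1, the E olefin, and survival of the silyl ethers: C8 is secondary and reached through a five-membered ring whereas C9 is primary and needs a six-membered ring, C1 is out of reach because C7 and C1 are trans on the cyclopropane, the C2 chain should sit away from the ring and hence cis to the C10 methyl in the bisected cation, and substoichiometric BF3 at low temperature should spare the TBS and TBDPS ethers, which are also poorer nucleophiles than the ester carbonyl.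

**Step 10**
Reactants: 20 (4S,5S)-4-{[(tert-butyldimethylsilyl)oxy]methyl}-5-[(2E,6Z)-6-{[(tert-butyldiphenylsilyl)oxy]methyl}-7-iodo-2-methylhepta-2,6-dien-1-yl]-3-methylideneoxolan-2-one
Product: 21 (4S,5S)-5-[(2E,6Z)-6-{[(tert-butyldiphenylsilyl)oxy]methyl}-7-iodo-2-methylhepta-2,6-dien-1-yl]-4-(hydroxymethyl)-3-methylideneoxolan-2-one
Conditions: HF·pyridine, pyridine, THF, 0 °C
Reagents that add atoms: none
Why: Buffered fluoride desilylation should cleave the primary TBS ether much faster than the bulkier TBDPS ether and leave the lactone untouched.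

**Step 11**
Reactants: 21 (4S,5S)-5-[(2E,6Z)-6-{[(tert-butyldiphenylsilyl)oxy]methyl}-7-iodo-2-methylhepta-2,6-dien-1-yl]-4-(hydroxymethyl)-3-methylideneoxolan-2-one
Product: 22 (2S,3R)-2-[(2E,6Z)-6-{[(tert-butyldiphenylsilyl)oxy]methyl}-7-iodo-2-methylhepta-2,6-dien-1-yl]-4-methylidene-5-oxooxolane-3-carbaldehyde
Conditions: Dess–Martin periodinane, NaHCO3, CH2Cl2, 0 °C
Reagents that add atoms: none
Why: Buffered Dess–Martin oxidation should give the aldehyde without epimerising C7 or moving the exocyclic olefin into conjugation.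

**Step 12**
Reactants: 22 (2S,3R)-2-[(2E,6Z)-6-{[(tert-butyldiphenylsilyl)oxy]methyl}-7-iodo-2-methylhepta-2,6-dien-1-yl]-4-methylidene-5-oxooxolane-3-carbaldehyde
Product: 23 (3aS,4R,5Z,9E,11aS)-6-{[(tert-butyldiphenylsilyl)oxy]methyl}-4-hydroxy-10-methyl-3-methylidene-3a,4,7,8,11,11a-hexahydrocyclodeca[b]furan-2(3H)-one
Conditions: CrCl2 (10 equiv), NiCl2 (cat.), DMSO/THF, 2 mM, rt
Reagents that add atoms: none
Why: Intramolecular Nozaki–Hiyama–Kishi reaction: the alkenylchromium, formed with retention of the C4=C5 geometry, should add to the aldehyde at high dilution and close the ten-membered ring, the C6 carbinol (4R) arising from attack on the aldehyde face that keeps the Cr-bound oxygen on the outside of the crown-shaped ring (H6 anti to H7).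

**Step 13**
Reactants: 23 (3aS,4R,5Z,9E,11aS)-6-{[(tert-butyldiphenylsilyl)oxy]methyl}-4-hydroxy-10-methyl-3-methylidene-3a,4,7,8,11,11a-hexahydrocyclodeca[b]furan-2(3H)-one
Product: 24 (3aS,4R,5Z,9E,11aS)-4-hydroxy-6-(hydroxymethyl)-10-methyl-3-methylidene-3a,4,7,8,11,11a-hexahydrocyclodeca[b]furan-2(3H)-one
Conditions: TBAF, AcOH (1:1), THF, 0 °C → rt
Reagents that add atoms: none
Why: Acetic-acid-buffered fluoride desilylation should free the primary allylic alcohol without base-induced translactonisation to O6.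

**Step 14**
Reactants: 25 tert-butyl prop-2-enoate; 26 acetaldehyde
Product: 27 tert-butyl 3-hydroxy-2-methylidenebutanoate (racemic)
Conditions: DABCO (20 mol %), neat, rt
Reagents that add atoms: none
Why: Morita–Baylis–Hillman reaction joins the acrylate α-carbon to acetaldehyde; the racemic carbinol centre is removed in step 15.

**Step 15**
Reactants: 27 tert-butyl 3-hydroxy-2-methylidenebutanoate
Product: 29 tert-butyl (2E)-2-(acetoxymethyl)but-2-enoate, via secondary acetate 28 (not isolated)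
Conditions: Ac2O, Et3N, DMAP (cat.), CH2Cl2, 0 °C; then DABCO (0.2 equiv), THF, 65 °C
Reagents that add atoms: acetic anhydride, CC(=O)OC(C)=O
Why: Acetylation followed by DABCO-catalysed SN2′/SN2′ 1,3-transposition of the Baylis–Hillman acetate should give the thermodynamically preferred primary acetate with the (E)-trisubstituted olefin (ester trans to methyl).

**Step 16**
Reactants: 29 tert-butyl (2E)-2-(acetoxymethyl)but-2-enoate
Product: 30 (2E)-2-(acetoxymethyl)but-2-enoic acid
Conditions: TFA, CH2Cl2, 0 °C → rt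
Reagents that add atoms: none
Why: Acidolysis of the tert-butyl ester (E1 loss of isobutene) should free the acid while the acetate survives.

**Step 17**
Reactants: 24 (3aS,4R,5Z,9E,11aS)-4-hydroxy-6-(hydroxymethyl)-10-methyl-3-methylidene-3a,4,7,8,11,11a-hexahydrocyclodeca[b]furan-2(3H)-one; 30 (2E)-2-(acetoxymethyl)but-2-enoic acid
Product: 32 [(3aS,4R,5Z,9E,11aS)-4-hydroxy-10-methyl-3-methylidene-2-oxo-2,3,3a,4,7,8,11,11a-octahydrocyclodeca[b]furan-6-yl]methyl (2E)-2-(acetoxymethyl)but-2-enoate (CNP0184624.1), via acid chloride 31 (not isolated)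
Conditions: 30, (COCl)2, DMF (cat.), CH2Cl2, 0 °C, then concentrate; 24, 2,4,6-collidine, CH2Cl2, −40 °C
Reagents that add atoms: none
Why: Acylation with the acid chloride under weak-base control at low temperature should select the unhindered primary allylic C15 hydroxyl over the flanked secondary C6 hydroxyl and should not isomerise the side-chain olefin.

**Compound list**
1 | 2-[(tert-butyldimethylsilyl)oxy]acetaldehyde | O=CCO[Si](C)(C)C(C)(C)C | starting material
2 | tert-butyl 2-(triphenyl-λ5-phosphanylidene)acetate | CC(C)(C)OC(=O)C=P(c1ccccc1)(c1ccccc1)c1ccccc1 | starting material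
3 | tert-butyl (2E)-4-[(tert-butyldimethylsilyl)oxy]but-2-enoate | CC(C)(C)OC(=O)/C=C/CO[Si](C)(C)C(C)(C)C | intermediate
4 | (2-methylprop-1-en-1-yl)boronic acid | CC(C)=CB(O)O | starting material
5 | tert-butyl (3R)-3-{[(tert-butyldimethylsilyl)oxy]methyl}-5-methylhex-4-enoate | CC(C)(C)OC(=O)C[C@@H](CO[Si](C)(C)C(C)(C)C)C=C(C)C | intermediate
6 | tert-butyl (3S)-3-{[(tert-butyldimethylsilyl)oxy]methyl}-2-[(dimethylamino)methyl]-5-methylhex-4-enoate (C2 epimers; Mannich base) | CC(C)(C)OC(=O)C(CN(C)C)[C@@H](CO[Si](C)(C)C(C)(C)C)C=C(C)C | intermediate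
7 | N-trimethylammonium iodide of 6 | CC(C)(C)OC(=O)C(C[N+](C)(C)C)[C@@H](CO[Si](C)(C)C(C)(C)C)C=C(C)C.[I-] | intermediate
8 | tert-butyl 2-[(2S)-1-[(tert-butyldimethylsilyl)oxy]-4-methylpent-3-en-2-yl]prop-2-enoate | CC(C)(C)OC(=O)C(=C)[C@@H](CO[Si](C)(C)C(C)(C)C)C=C(C)C | intermediate
9 | tert-butyl 2-[(2S,3E)-1-[(tert-butyldimethylsilyl)oxy]-5-hydroxy-4-methylpent-3-en-2-yl]prop-2-enoate | CC(C)(C)OC(=O)C(=C)[C@@H](CO[Si](C)(C)C(C)(C)C)/C=C(\C)CO | intermediate
10 | tert-butyl 2-[(2S,3E)-1-[(tert-butyldimethylsilyl)oxy]-4-methyl-5-oxopent-3-en-2-yl]prop-2-enoate | CC(C)(C)OC(=O)C(=C)[C@@H](CO[Si](C)(C)C(C)(C)C)/C=C(\C)C=O | intermediate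
11 | prop-2-yn-1-ol | C#CCO | starting material
12 | vinylmagnesium bromide | C=C[Mg]Br | starting material
13 | bromomagnesium (2Z)-2-[(bromomagnesio)methylidene]but-3-en-1-olate | C=C/C(CO[Mg]Br)=C/[Mg]Br | intermediate
14 | (2Z)-2-(iodomethylidene)but-3-en-1-ol | C=C/C(CO)=C/I | intermediate
15 | tert-butyl{[(2Z)-2-(iodomethylidene)but-3-en-1-yl]oxy}diphenylsilane | C=C/C(CO[Si](C(C)(C)C)(c1ccccc1)c1ccccc1)=C/I | intermediate
16 | [(3Z)-3-{[(tert-butyldiphenylsilyl)oxy]methyl}-4-iodobut-3-en-1-yl]diethylborane | CCB(CC)CC/C(CO[Si](C(C)(C)C)(c1ccccc1)c1ccccc1)=C/I | intermediate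
17 | bis[(3Z)-3-{[(tert-butyldiphenylsilyl)oxy]methyl}-4-iodobut-3-en-1-yl]zinc | I/C=C(/CC[Zn]CC/C(CO[Si](C(C)(C)C)(c1ccccc1)c1ccccc1)=C/I)CO[Si](C(C)(C)C)(c1ccccc1)c1ccccc1 | intermediate
18 | tert-butyl 2-[(2S,3E,5S,8Z)-1-[(tert-butyldimethylsilyl)oxy]-8-{[(tert-butyldiphenylsilyl)oxy]methyl}-5-hydroxy-9-iodo-4-methylnona-3,8-dien-2-yl]prop-2-enoate | CC(C)(C)OC(=O)C(=C)[C@@H](CO[Si](C)(C)C(C)(C)C)/C=C(\C)[C@@H](O)CC/C(CO[Si](C(C)(C)C)(c1ccccc1)c1ccccc1)=C/I | intermediate
19 | tert-butyl 2-{(1S)-2-[(tert-butyldimethylsilyl)oxy]-1-[(1R,2S)-2-{(1S,4Z)-4-{[(tert-butyldiphenylsilyl)oxy]methyl}-1-hydroxy-5-iodopent-4-en-1-yl}-2-methylcyclopropyl]ethyl}prop-2-enoate | CC(C)(C)OC(=O)C(=C)[C@@H](CO[Si](C)(C)C(C)(C)C)[C@H]1C[C@]1(C)[C@@H](O)CC/C(CO[Si](C(C)(C)C)(c1ccccc1)c1ccccc1)=C/I | intermediate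
20 | (4S,5S)-4-{[(tert-butyldimethylsilyl)oxy]methyl}-5-[(2E,6Z)-6-{[(tert-butyldiphenylsilyl)oxy]methyl}-7-iodo-2-methylhepta-2,6-dien-1-yl]-3-methylideneoxolan-2-one | C=C1C(=O)O[C@@H](C/C(C)=C/CC/C(CO[Si](C(C)(C)C)(c2ccccc2)c2ccccc2)=C/I)[C@@H]1CO[Si](C)(C)C(C)(C)C | intermediate
21 | (4S,5S)-5-[(2E,6Z)-6-{[(tert-butyldiphenylsilyl)oxy]methyl}-7-iodo-2-methylhepta-2,6-dien-1-yl]-4-(hydroxymethyl)-3-methylideneoxolan-2-one | C=C1C(=O)O[C@@H](C/C(C)=C/CC/C(CO[Si](C(C)(C)C)(c2ccccc2)c2ccccc2)=C/I)[C@@H]1CO | intermediate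
22 | (2S,3R)-2-[(2E,6Z)-6-{[(tert-butyldiphenylsilyl)oxy]methyl}-7-iodo-2-methylhepta-2,6-dien-1-yl]-4-methylidene-5-oxooxolane-3-carbaldehyde | C=C1C(=O)O[C@@H](C/C(C)=C/CC/C(CO[Si](C(C)(C)C)(c2ccccc2)c2ccccc2)=C/I)[C@@H]1C=O | intermediate
23 | (3aS,4R,5Z,9E,11aS)-6-{[(tert-butyldiphenylsilyl)oxy]methyl}-4-hydroxy-10-methyl-3-methylidene-3a,4,7,8,11,11a-hexahydrocyclodeca[b]furan-2(3H)-one | C=C1C(=O)O[C@H]2C/C(C)=C/CC/C(CO[Si](C(C)(C)C)(c3ccccc3)c3ccccc3)=C/[C@@H](O)[C@H]12 | intermediate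
24 | (3aS,4R,5Z,9E,11aS)-4-hydroxy-6-(hydroxymethyl)-10-methyl-3-methylidene-3a,4,7,8,11,11a-hexahydrocyclodeca[b]furan-2(3H)-one | C=C1C(=O)O[C@H]2C/C(C)=C/CC/C(CO)=C/[C@@H](O)[C@H]12 | intermediate
25 | tert-butyl prop-2-enoate | C=CC(=O)OC(C)(C)C | starting material
26 | acetaldehyde | CC=O | starting material
27 | tert-butyl 3-hydroxy-2-methylidenebutanoate (racemic) | CC(O)C(=C)C(=O)OC(C)(C)C | intermediate
28 | tert-butyl 3-acetoxy-2-methylidenebutanoate (racemic) | CC(OC(C)=O)C(=C)C(=O)OC(C)(C)C | intermediate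
29 | tert-butyl (2E)-2-(acetoxymethyl)but-2-enoate | C/C=C(COC(C)=O)/C(=O)OC(C)(C)C | intermediate
30 | (2E)-2-(acetoxymethyl)but-2-enoic acid | C/C=C(COC(C)=O)/C(=O)O | intermediate
31 | (2E)-2-(acetoxymethyl)but-2-enoyl chloride | C/C=C(COC(C)=O)/C(=O)Cl | intermediate
32 | [(3aS,4R,5Z,9E,11aS)-4-hydroxy-10-methyl-3-methylidene-2-oxo-2,3,3a,4,7,8,11,11a-octahydrocyclodeca[b]furan-6-yl]methyl (2E)-2-(acetoxymethyl)but-2-enoate | C=C1C(=O)O[C@H]2C/C(C)=C/CC/C(COC(=O)/C(=C/C)COC(C)=O)=C/[C@@H](O)[C@H]12 | target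

**Step count:** 17 steps in total. Longest linear sequence: 12 steps (1, 2, 3, 4, 7, 8, 9, 10, 11, 12, 13, 17).

**Steps most likely to fail**

Step 9. What may go wrong: erosion of the E geometry when the cyclopropane opens, competing capture of the cation at C9 or by a silyl ether oxygen, or acid-induced loss of a silyl group. Fallback with known chemistry, setting out from 10 (with zinc reagent 17) and returning at 20: the addition of step 7 is run with (+)-MIB to give the (5R)-epimeric allylic alcohol tert-butyl 2-[(2S,3E,5R,8Z)-1-[(tert-butyldimethylsilyl)oxy]-8-{[(tert-butyldiphenylsilyl)oxy]methyl}-5-hydroxy-9-iodo-4-methylnona-3,8-dien-2-yl]prop-2-enoate F1. Hydroxyl-directed Simmons–Smith cyclopropanation then gives the cyclopropyl carbinol with the antipodal ring, tert-butyl 2-{(1S)-2-[(tert-butyldimethylsilyl)oxy]-1-[(1S,2R)-2-{(1R,4Z)-4-{[(tert-butyldiphenylsilyl)oxy]methyl}-1-hydroxy-5-iodopent-4-en-1-yl}-2-methylcyclopropyl]ethyl}prop-2-enoate F2. The two-stage Julia–Johnson protocol (PBr3, 2,4,6-collidine, LiBr, Et2O, −78 °C; then ZnBr2, 0 °C) should open it with bromide at C8 with inversion to the (E)-homoallylic bromide tert-butyl (3S,4R,6E,10Z)-4-bromo-3-{[(tert-butyldimethylsilyl)oxy]methyl}-10-{[(tert-butyldiphenylsilyl)oxy]methyl}-11-iodo-6-methyl-2-methylideneundeca-6,10-dienoate F3. TMSOTf/2,6-lutidine then frees the acid (3S,4R,6E,10Z)-4-bromo-3-{[(tert-butyldimethylsilyl)oxy]methyl}-10-{[(tert-butyldiphenylsilyl)oxy]methyl}-11-iodo-6-methyl-2-methylideneundeca-6,10-dienoic acid F4, and Cs2CO3 in DMF closes the lactone by carboxylate SN2 displacement with a second inversion, which arrives at 20.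

Step 12. What may go wrong: poor facial selectivity at C6 during ring closure, oligomerisation competing with the ten-membered ring closure, or epimerisation of the α-branched aldehyde. Fallback setting out from 22 and returning at 23: the closure is run as described and the epimeric carbinol (3aS,4S,5Z,9E,11aS)-6-{[(tert-butyldiphenylsilyl)oxy]methyl}-4-hydroxy-10-methyl-3-methylidene-3a,4,7,8,11,11a-hexahydrocyclodeca[b]furan-2(3H)-one F5 (alone or mixed with 23) is oxidised with Dess–Martin periodinane to the cross-conjugated enone (3aR,5Z,9E,11aS)-6-{[(tert-butyldiphenylsilyl)oxy]methyl}-10-methyl-3-methylidene-7,8,11,11a-tetrahydrocyclodeca[b]furan-2,4(3H,3aH)-dione F6. Reagent-controlled Corey–Bakshi–Shibata reduction ((R)-Me-CBS, catecholborane, −78 °C, the alkenyl arm as the large group) should then return the (4R)-alcohol 23.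

Step 8. What may go wrong: insufficient syn facial selectivity in the directed cyclopropanation (a mismatched influence of C7, or incomplete enantiocontrol carried over from step 7), which would give the wrong C8 configuration after step 9. Fallback setting out from 9 (isolated by leaving out the MnO2 stage of step 4) and returning at 19: reagent-controlled asymmetric Simmons–Smith cyclopropanation of the primary allylic alcohol (Zn(CH2I)2·DME, (4R,5R)-2-butyl-N,N,N′,N′-tetramethyl-1,3,2-dioxaborolane-4,5-dicarboxamide) should give tert-butyl 2-{(1S)-2-[(tert-butyldimethylsilyl)oxy]-1-[(1R,2S)-2-(hydroxymethyl)-2-methylcyclopropyl]ethyl}prop-2-enoate F7. Dess–Martin oxidation gives the configurationally stable aldehyde tert-butyl 2-{(1S)-2-[(tert-butyldimethylsilyl)oxy]-1-[(1R,2S)-2-formyl-2-methylcyclopropyl]ethyl}prop-2-enoate F8. Addition of zinc reagent 17 as in step 7, where the C1 configuration no longer matters, gives 19 together with its C1 epimer tert-butyl 2-{(1S)-2-[(tert-butyldimethylsilyl)oxy]-1-[(1R,2S)-2-{(1R,4Z)-4-{[(tert-butyldiphenylsilyl)oxy]methyl}-1-hydroxy-5-iodopent-4-en-1-yl}-2-methylcyclopropyl]ethyl}prop-2-enoate F9. Both should converge on 20 in step 9 because C1 becomes sp2.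

**Further compounds**
F1 | step 9 | tert-butyl 2-[(2S,3E,5R,8Z)-1-[(tert-butyldimethylsilyl)oxy]-8-{[(tert-butyldiphenylsilyl)oxy]methyl}-5-hydroxy-9-iodo-4-methylnona-3,8-dien-2-yl]prop-2-enoate | CC(C)(C)OC(=O)C(=C)[C@@H](CO[Si](C)(C)C(C)(C)C)/C=C(\C)[C@H](O)CC/C(CO[Si](C(C)(C)C)(c1ccccc1)c1ccccc1)=C/I
F2 | step 9 | tert-butyl 2-{(1S)-2-[(tert-butyldimethylsilyl)oxy]-1-[(1S,2R)-2-{(1R,4Z)-4-{[(tert-butyldiphenylsilyl)oxy]methyl}-1-hydroxy-5-iodopent-4-en-1-yl}-2-methylcyclopropyl]ethyl}prop-2-enoate | CC(C)(C)OC(=O)C(=C)[C@@H](CO[Si](C)(C)C(C)(C)C)[C@@H]1C[C@@]1(C)[C@H](O)CC/C(CO[Si](C(C)(C)C)(c1ccccc1)c1ccccc1)=C/I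
F3 | step 9 | tert-butyl (3S,4R,6E,10Z)-4-bromo-3-{[(tert-butyldimethylsilyl)oxy]methyl}-10-{[(tert-butyldiphenylsilyl)oxy]methyl}-11-iodo-6-methyl-2-methylideneundeca-6,10-dienoate | CC(C)(C)OC(=O)C(=C)[C@@H](CO[Si](C)(C)C(C)(C)C)[C@H](Br)C/C(C)=C/CC/C(CO[Si](C(C)(C)C)(c1ccccc1)c1ccccc1)=C/I
F4 | step 9 | (3S,4R,6E,10Z)-4-bromo-3-{[(tert-butyldimethylsilyl)oxy]methyl}-10-{[(tert-butyldiphenylsilyl)oxy]methyl}-11-iodo-6-methyl-2-methylideneundeca-6,10-dienoic acid | OC(=O)C(=C)[C@@H](CO[Si](C)(C)C(C)(C)C)[C@H](Br)C/C(C)=C/CC/C(CO[Si](C(C)(C)C)(c1ccccc1)c1ccccc1)=C/I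
F5 | step 12 | (3aS,4S,5Z,9E,11aS)-6-{[(tert-butyldiphenylsilyl)oxy]methyl}-4-hydroxy-10-methyl-3-methylidene-3a,4,7,8,11,11a-hexahydrocyclodeca[b]furan-2(3H)-one | C=C1C(=O)O[C@H]2C/C(C)=C/CC/C(CO[Si](C(C)(C)C)(c3ccccc3)c3ccccc3)=C/[C@H](O)[C@H]12
F6 | step 12 | (3aR,5Z,9E,11aS)-6-{[(tert-butyldiphenylsilyl)oxy]methyl}-10-methyl-3-methylidene-7,8,11,11a-tetrahydrocyclodeca[b]furan-2,4(3H,3aH)-dione | C=C1C(=O)O[C@H]2C/C(C)=C/CC/C(CO[Si](C(C)(C)C)(c3ccccc3)c3ccccc3)=C/C(=O)[C@H]12
F7 | step 8 | tert-butyl 2-{(1S)-2-[(tert-butyldimethylsilyl)oxy]-1-[(1R,2S)-2-(hydroxymethyl)-2-methylcyclopropyl]ethyl}prop-2-enoate | CC(C)(C)OC(=O)C(=C)[C@@H](CO[Si](C)(C)C(C)(C)C)[C@H]1C[C@]1(C)CO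
F8 | step 8 | tert-butyl 2-{(1S)-2-[(tert-butyldimethylsilyl)oxy]-1-[(1R,2S)-2-formyl-2-methylcyclopropyl]ethyl}prop-2-enoate | CC(C)(C)OC(=O)C(=C)[C@@H](CO[Si](C)(C)C(C)(C)C)[C@H]1C[C@]1(C)C=O
F9 | step 8 | tert-butyl 2-{(1S)-2-[(tert-butyldimethylsilyl)oxy]-1-[(1R,2S)-2-{(1R,4Z)-4-{[(tert-butyldiphenylsilyl)oxy]methyl}-1-hydroxy-5-iodopent-4-en-1-yl}-2-methylcyclopropyl]ethyl}prop-2-enoate | CC(C)(C)OC(=O)C(=C)[C@@H](CO[Si](C)(C)C(C)(C)C)[C@H]1C[C@]1(C)[C@H](O)CC/C(CO[Si](C(C)(C)C)(c1ccccc1)c1ccccc1)=C/I
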